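The route rests on disconnecting the bridging C3–O bond of the 7-oxabicyclo[2.2.1]heptane end group. The key step is a transannular Mitsunobu cyclodehydration: the tertiary C6 hydroxyl displaces the activated C3 hydroxyl with inversion, closing the oxolane ring O–C3–C2–C1–C6 across the preformed cyclohexane. It exploits the trans-1,4 relation of O3 and O6 and the cis C5/C6 diol, which leaves the C5 hydroxyl exo. The precursor is a monocyclic C15 cyclohexane-1,2,4-triol made from (S)-phorenol by epoxidation, alkynylation and hydride reduction. The trihydroxy end group comes from (R)-phorenol, and the two C15 phosphonium salts are joined through the C10 dialdehyde by two Wittig reactions.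

Key step: step 16

Remark: the structure is read as the all-E (3R,5R,6S,3'R,5'S,6'S) isomer, with the C5 hydroxyl exo (cis to the oxygen bridge) and the C5' hydroxyl trans to the mutually cis C3' and C6' hydroxyls; compounds 1, 6, 11, 17 and 26 are taken as commercial.

**Right-hand C15 fragment (steps 1–9)**

Step 1
Reactants: 1 ketoisophorone (2,6,6-trimethylcyclohex-2-ene-1,4-dione)
Product: 2 (R)-4-hydroxy-2,6,6-trimethylcyclohex-2-en-1-one ((R)-phorenol)
Conditions: RuCl(p-cymene)[(R,R)-TsDPEN] (cat.), KOH (cat.), i-PrOH, rt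
Reagents that add atoms: none
Why: Noyori–Ikariya asymmetric transfer hydrogenation should reduce only the unhindered C4 carbonyl (the other is shielded by the gem-dimethyl carbon), the chiral ruthenium hydride setting the carbinol centre with the alkenyl flank playing the part of the aryl group of an aryl ketone.

Step 2
Reactants: 2 (R)-phorenol
Product: 3 (R)-4-[(tert-butyldimethylsilyl)oxy]-2,6,6-trimethylcyclohex-2-en-1-one
Conditions: TBSCl, imidazole, DMF, rt
Reagents that add atoms: tert-butyldimethylsilyl chloride, CC(C)(C)[Si](C)(C)Cl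
Why: Silylation of the secondary alcohol protects it for the enolate chemistry and leaves the stereocentre untouched.

Step 3
Reactants: 3 silyl ether of (R)-phorenol
Product: 5 (4S)-4-[(tert-butyldimethylsilyl)oxy]-2,6,6-trimethylcyclohex-1-en-1-yl trifluoromethanesulfonate, via lithium enolate 4 (not isolated)
Conditions: LiBH(s-Bu)3, THF, −78 °C; then PhNTf2, −78 °C to rt
Reagents that add atoms: N-phenylbis(trifluoromethanesulfonimide), O=S(=O)(N(c1ccccc1)S(=O)(=O)C(F)(F)F)C(F)(F)F; lithium tri-sec-butylborohydride, [Li+].CCC(C)[BH-](C(C)CC)C(C)CC (lithium of intermediate 4 only)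
Why: Reductive triflation: conjugate hydride addition to the β-unsubstituted enone gives one regiodefined enolate, which is trapped on oxygen as the tetrasubstituted enol triflate, the carbinol centre being untouched (its descriptor changes only through the priority rules).

Step 4
Reactants: 5 enol triflate; 6 methyl vinyl ketone (but-3-en-2-one)
Product: 7 (E)-4-[(4S)-4-[(tert-butyldimethylsilyl)oxy]-2,6,6-trimethylcyclohex-1-en-1-yl]but-3-en-2-one
Conditions: Pd(OAc)2 (cat.), PPh3, Et3N, DMF, 70 °C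
Reagents that add atoms: none
Why: Mizoroki–Heck reaction: oxidative addition of the alkenyl triflate, insertion of the enone at its terminal carbon and syn β-hydride elimination should give the (E)-dienone.

Step 5
Reactants: 7 silyloxy dienone
Product: 8 (E)-4-[(4S)-4-hydroxy-2,6,6-trimethylcyclohex-1-en-1-yl]but-3-en-2-one ((3S)-3-hydroxy-β-ionone)
Conditions: Bu4NF, THF, 0 °C to rt
Reagents that add atoms: none
Why: Fluoride-induced desilylation frees the homoallylic hydroxyl that has to direct the next step.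

Step 6
Reactants: 8 (3S)-3-hydroxy-β-ionone
Product: 9 (E)-4-[(1S,4R,6R)-4-hydroxy-2,2,6-trimethyl-7-oxabicyclo[4.1.0]heptan-1-yl]but-3-en-2-one (epoxide cis to the hydroxyl)
Conditions: VO(acac)2 (cat.), t-BuOOH, toluene, 0 °C to rt
Reagents that add atoms: tert-butyl hydroperoxide, CC(C)(C)OO
Why: Hydroxyl-directed epoxidation: the homoallylic C3–OH binds the vanadium alkylperoxide and delivers oxygen to its own face of the electron-rich tetrasubstituted C5=C6 bond (the enone double bond is too electron-poor), which sets C5 and C6.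

Step 7
Reactants: 9 cis-epoxy alcohol
Product: 10 (E)-4-[(1S,2S,4R)-1,2,4-trihydroxy-2,6,6-trimethylcyclohexyl]but-3-en-2-one
Conditions: HClO4 (cat.), THF/H2O, 0 °C
Reagents that add atoms: water, O
Why: Acid-catalysed trans-diaxial epoxide hydrolysis: water should attack C5 with inversion because C6 is neopentylic and carries the electron-poor enone chain and because this is the Fürst–Plattner opening of the half-chair with an equatorial C3–OH, while the retained C6–O bond leaves the C6 hydroxyl cis to the C3 hydroxyl.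

Step 8
Reactants: 10 triol enone; 11 vinylmagnesium bromide
Product: 12 (1S,2S,4R)-1-[(1E)-3-hydroxy-3-methylpenta-1,4-dien-1-yl]-2,6,6-trimethylcyclohexane-1,2,4-triol (both epimers at the side-chain carbinol)
Conditions: CH2=CHMgBr (5 equiv), THF, −20 to 0 °C; then aq. NH4Cl
Reagents that add atoms: none
Why: Grignard 1,2-addition to the methyl ketone after deprotonation of the three hydroxyls, the β-carbon being shielded by the quaternary C6; the new carbinol centre is lost in the next step.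

Step 9
Reactants: 12 vinyl carbinol
Product: 13 [(2E,4E)-3-methyl-5-[(1S,2S,4R)-1,2,4-trihydroxy-2,6,6-trimethylcyclohexyl]penta-2,4-dien-1-yl]triphenylphosphonium bromide
Conditions: PPh3·HBr, MeOH, 0 °C to rt
Reagents that add atoms: triphenylphosphine hydrobromide, [Br-].c1ccccc1[PH+](c1ccccc1)c1ccccc1
Why: Ionisation of the doubly allylic tertiary alcohol and capture of the pentadienyl cation by PPh3 at the unhindered terminus (substitution with allylic transposition) should give the conjugated dienyl phosphonium salt in the more stable (E,E) geometry.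

**Left-hand C15 fragment (steps 10–17)**

Step 10
Reactants: 1 ketoisophorone
Product: 14 (S)-4-hydroxy-2,6,6-trimethylcyclohex-2-en-1-one ((S)-phorenol)
Conditions: RuCl(p-cymene)[(S,S)-TsDPEN] (cat.), KOH (cat.), i-PrOH, rt
Reagents that add atoms: none
Why: The same Noyori–Ikariya transfer hydrogenation with the enantiomeric catalyst sets the opposite carbinol configuration.

Step 11
Reactants: 14 (S)-phorenol
Product: 15 (1S)-3,5,5-trimethyl-4-oxocyclohex-2-en-1-yl 2,2-dimethylpropanoate
Conditions: t-BuCOCl, pyridine, DMAP (cat.), CH2Cl2, 0 °C to rt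
Reagents that add atoms: pivaloyl chloride, CC(C)(C)C(Cl)=O
Why: Acylation gives a bulky ester that steers the epoxidation, survives the acetylide and is removed by the hydride in step 15.

Step 12
Reactants: 15 pivalate
Product: 16 (1R,2S,6R)-4,4,6-trimethyl-5-oxo-7-oxabicyclo[4.1.0]heptan-2-yl 2,2-dimethylpropanoate (epoxide trans to the ester)
Conditions: t-BuOOH, DBU, CH2Cl2, 0 °C to rt
Reagents that add atoms: tert-butyl hydroperoxide, CC(C)(C)OO
Why: Weitz–Scheffer nucleophilic epoxidation: the peroxide anion adds to C4 anti to the neighbouring pivaloyloxy group and the enolate closes the epoxide on that face, setting C4 and C5.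

Step 13
Reactants: 17 (E)-3-methylpent-2-en-4-yn-1-ol
Product: 18 tert-butyldimethyl{[(2E)-3-methylpent-2-en-4-yn-1-yl]oxy}silane
Conditions: TBSCl, imidazole, CH2Cl2, rt
Reagents that add atoms: tert-butyldimethylsilyl chloride, CC(C)(C)[Si](C)(C)Cl
Why: Silylation masks the primary allylic alcohol so that only the secondary ring hydroxyl can be activated in step 16.

Step 14
Reactants: 18 silyl enyne; 16 epoxy ketone
Product: 20 (1R,2S,5R,6R)-5-[(3E)-5-[(tert-butyldimethylsilyl)oxy]-3-methylpent-3-en-1-yn-1-yl]-5-hydroxy-4,4,6-trimethyl-7-oxabicyclo[4.1.0]heptan-2-yl 2,2-dimethylpropanoate, via lithium acetylide 19 (not isolated)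
Conditions: n-BuLi, THF, −78 °C; then 16, −78 to −30 °C; then H2O
Reagents that add atoms: n-butyllithium, [Li+].[CH2-]CCC (lithium of intermediate 19 only)
Why: 1,2-Addition of the acetylide to the non-enolisable ketone should occur from the face opposite the epoxide oxygen and the pseudoaxial C1 methyl, so the new C6 hydroxyl is cis to the epoxide and trans to the ester.

Step 15
Reactants: 20 propargylic alcohol
Product: 21 (1S,2R,4S)-1-[(1E,3E)-5-[(tert-butyldimethylsilyl)oxy]-3-methylpenta-1,3-dien-1-yl]-2,6,6-trimethylcyclohexane-1,2,4-triol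
Conditions: LiAlH4 (excess), THF, 0 to 50 °C; then H2O, aq. NaOH
Reagents that add atoms: none
Why: Hydride reduction does three jobs: alkoxide-directed trans-hydroalumination of the propargylic alcohol gives the (E)-alkene, the pivalate is cleaved, and hydride opens the epoxide at the secondary C4 anti to the oxygen, so C5 keeps its oxygen and configuration.

Step 16
Reactants: 21 triol
Product: 23 (1S,2R,4R)-1-[(1E,3E)-5-[(tert-butyldimethylsilyl)oxy]-3-methylpenta-1,3-dien-1-yl]-2,6,6-trimethyl-7-oxabicyclo[2.2.1]heptan-2-ol, via alkoxyphosphonium salt 22 (not isolated)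
Conditions: PPh3, DIAD, toluene, 0 to 60 °C
Reagents that add atoms: triphenylphosphine, c1ccccc1P(c1ccccc1)c1ccccc1, and diisopropyl azodicarboxylate, CC(C)OC(=O)N=NC(=O)OC(C)C (atoms of intermediate 22 only; none remain in 23)
Why: The PPh3/DIAD betaine activates the only secondary hydroxyl (C3–OH) as an alkoxyphosphonium with retention, and the tertiary C6–OH, trans-1,4 to it, displaces Ph3P=O by intramolecular SN2 through the boat conformer. The closest known reaction type is the Mitsunobu cyclodehydration of 1,4-diols to oxolanes. The single new C3–O bond closes the labelled oxolane O–C3–C2–C1–C6 as a 5-exo-tet transannular etherification and, with it, the second oxolane O–C3–C4–C5–C6, the carbocycle being already present. C3 is inverted by the SN2 geometry and becomes the bridgehead cis to C6, while C5 and C6 come unchanged from 21, which leaves the C5 hydroxyl exo. The step needs activation of C3–OH over the two hindered tertiary hydroxyls, which sterics should secure, and it must avoid alkoxide conditions, because a C5 alkoxide 1,3 to a C3 leaving group would undergo Grob fragmentation. The neutral conditions and the blocking of external nucleophiles by the syn-axial C1 methyl and C5 hydroxyl should leave the C6 oxygen as the only competent nucleophile.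

Step 17
Reactants: 23 bicyclic silyl ether
Product: 25 [(2E,4E)-5-[(1S,2R,4R)-2-hydroxy-2,6,6-trimethyl-7-oxabicyclo[2.2.1]heptan-1-yl]-3-methylpenta-2,4-dien-1-yl]triphenylphosphonium bromide, via allylic alcohol 24 (not isolated)
Conditions: PPh3·HBr, MeOH, rt
Reagents that add atoms: triphenylphosphine hydrobromide, [Br-].c1ccccc1[PH+](c1ccccc1)c1ccccc1
Why: HBr-catalysed methanolysis of the allylic silyl ether is followed by substitution of the dienylic primary alcohol by PPh3 through its allylic cation, conditions under which the bridged ether and the non-allylic tertiary alcohol should persist.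

**Assembly (steps 18–19)**

Step 18
Reactants: 25 left-hand phosphonium bromide; 26 (2E,4E,6E)-2,7-dimethylocta-2,4,6-trienedial (3 equiv)
Product: 28 (2E,4E,6E,8E,10E,12E)-13-[(1S,2R,4R)-2-hydroxy-2,6,6-trimethyl-7-oxabicyclo[2.2.1]heptan-1-yl]-2,7,11-trimethyltrideca-2,4,6,8,10,12-hexaenal, via phosphorus ylide 27 (not isolated)
Conditions: NaOMe, MeOH/CH2Cl2, 0 °C to rt; then I2 (cat.), CH2Cl2, daylight
Reagents that add atoms: none
Why: Wittig olefination of one aldehyde group of the symmetrical dialdehyde by the semi-stabilised ylide, the excess of 26 suppressing double condensation and iodine equilibrating any (Z) isomer at the new C11=C12 bond to the all-E polyene.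

Step 19
Reactants: 13 right-hand phosphonium bromide; 28 C25 aldehyde
Product: 30 (all-E)-(3R,5R,6S,3'R,5'S,6'S)-3,6-epoxy-5,6,5',6'-tetrahydro-β,β-carotene-5,3',5',6'-tetrol (target), via phosphorus ylide 29 (not isolated)
Conditions: NaOMe, MeOH/CH2Cl2, 0 °C to rt; then I2 (cat.), CH2Cl2, daylight
Reagents that add atoms: none
Why: The second Wittig olefination forms the C11'=C12' bond in the presence of the free hydroxyls, and iodine-catalysed equilibration should give the all-E nonaene without touching any stereocentre.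

**Compound list**

1 | ketoisophorone (2,6,6-trimethylcyclohex-2-ene-1,4-dione) | CC1=CC(=O)CC(C)(C)C1=O | starting material
2 | (R)-4-hydroxy-2,6,6-trimethylcyclohex-2-en-1-one | O=C1C(C)(C)C[C@@H](O)C=C1C | intermediate
3 | (R)-4-[(tert-butyldimethylsilyl)oxy]-2,6,6-trimethylcyclohex-2-en-1-one | O=C1C(C)(C)C[C@@H](O[Si](C)(C)C(C)(C)C)C=C1C | intermediate
4 | lithium (4S)-4-[(tert-butyldimethylsilyl)oxy]-2,6,6-trimethylcyclohex-1-en-1-olate | [Li+].[O-]C1=C(C)C[C@H](O[Si](C)(C)C(C)(C)C)CC1(C)C | intermediate (not isolated)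
5 | (4S)-4-[(tert-butyldimethylsilyl)oxy]-2,6,6-trimethylcyclohex-1-en-1-yl trifluoromethanesulfonate | CC1(C)C[C@@H](O[Si](C)(C)C(C)(C)C)CC(C)=C1OS(=O)(=O)C(F)(F)F | intermediate
6 | methyl vinyl ketone (but-3-en-2-one) | CC(=O)C=C | starting material
7 | (E)-4-[(4S)-4-[(tert-butyldimethylsilyl)oxy]-2,6,6-trimethylcyclohex-1-en-1-yl]but-3-en-2-one | CC(=O)/C=C/C1=C(C)C[C@H](O[Si](C)(C)C(C)(C)C)CC1(C)C | intermediate
8 | (E)-4-[(4S)-4-hydroxy-2,6,6-trimethylcyclohex-1-en-1-yl]but-3-en-2-one | CC(=O)/C=C/C1=C(C)C[C@H](O)CC1(C)C | intermediate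
9 | (E)-4-[(1S,4R,6R)-4-hydroxy-2,2,6-trimethyl-7-oxabicyclo[4.1.0]heptan-1-yl]but-3-en-2-one | CC(=O)/C=C/[C@@]12O[C@]1(C)C[C@H](O)CC2(C)C | intermediate
10 | (E)-4-[(1S,2S,4R)-1,2,4-trihydroxy-2,6,6-trimethylcyclohexyl]but-3-en-2-one | CC(=O)/C=C/[C@]1(O)C(C)(C)C[C@@H](O)C[C@]1(C)O | intermediate
11 | vinylmagnesium bromide | C=C[Mg]Br | starting material
12 | (1S,2S,4R)-1-[(1E)-3-hydroxy-3-methylpenta-1,4-dien-1-yl]-2,6,6-trimethylcyclohexane-1,2,4-triol (side-chain carbinol epimers) | C=CC(C)(O)/C=C/[C@]1(O)C(C)(C)C[C@@H](O)C[C@]1(C)O | intermediate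
13 | [(2E,4E)-3-methyl-5-[(1S,2S,4R)-1,2,4-trihydroxy-2,6,6-trimethylcyclohexyl]penta-2,4-dien-1-yl]triphenylphosphonium bromide | [Br-].c1ccccc1[P+](c1ccccc1)(c1ccccc1)C/C=C(C)/C=C/[C@]1(O)C(C)(C)C[C@@H](O)C[C@]1(C)O | intermediate
14 | (S)-4-hydroxy-2,6,6-trimethylcyclohex-2-en-1-one | O=C1C(C)(C)C[C@H](O)C=C1C | intermediate
15 | (1S)-3,5,5-trimethyl-4-oxocyclohex-2-en-1-yl 2,2-dimethylpropanoate | O=C1C(C)(C)C[C@H](OC(=O)C(C)(C)C)C=C1C | intermediate
16 | (1R,2S,6R)-4,4,6-trimethyl-5-oxo-7-oxabicyclo[4.1.0]heptan-2-yl 2,2-dimethylpropanoate | O=C1C(C)(C)C[C@H](OC(=O)C(C)(C)C)[C@H]2O[C@@]12C | intermediate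
17 | (E)-3-methylpent-2-en-4-yn-1-ol | C#C/C(C)=C/CO | starting material
18 | tert-butyldimethyl{[(2E)-3-methylpent-2-en-4-yn-1-yl]oxy}silane | C#C/C(C)=C/CO[Si](C)(C)C(C)(C)C | intermediate
19 | lithium acetylide of 18 | [Li+].[C-]#C/C(C)=C/CO[Si](C)(C)C(C)(C)C | intermediate (not isolated)
20 | (1R,2S,5R,6R)-5-[(3E)-5-[(tert-butyldimethylsilyl)oxy]-3-methylpent-3-en-1-yn-1-yl]-5-hydroxy-4,4,6-trimethyl-7-oxabicyclo[4.1.0]heptan-2-yl 2,2-dimethylpropanoate | CC(C)(C)[Si](C)(C)OC/C=C(C)/C#C[C@]1(O)C(C)(C)C[C@H](OC(=O)C(C)(C)C)[C@H]2O[C@@]12C | intermediate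
21 | (1S,2R,4S)-1-[(1E,3E)-5-[(tert-butyldimethylsilyl)oxy]-3-methylpenta-1,3-dien-1-yl]-2,6,6-trimethylcyclohexane-1,2,4-triol | CC(C)(C)[Si](C)(C)OC/C=C(C)/C=C/[C@]1(O)C(C)(C)C[C@H](O)C[C@@]1(C)O | intermediate
22 | C3-alkoxytriphenylphosphonium salt of 21 (hydrazide counter-ion) | CC(C)(C)[Si](C)(C)OC/C=C(C)/C=C/[C@]1(O)C(C)(C)C[C@H](O[P+](c2ccccc2)(c2ccccc2)c2ccccc2)C[C@@]1(C)O.CC(C)OC(=O)N[N-]C(=O)OC(C)C | intermediate (not isolated)
23 | (1S,2R,4R)-1-[(1E,3E)-5-[(tert-butyldimethylsilyl)oxy]-3-methylpenta-1,3-dien-1-yl]-2,6,6-trimethyl-7-oxabicyclo[2.2.1]heptan-2-ol | CC(C)(C)[Si](C)(C)OC/C=C(C)/C=C/[C@]12O[C@H](CC1(C)C)C[C@@]2(C)O | intermediate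
24 | (1S,2R,4R)-1-[(1E,3E)-5-hydroxy-3-methylpenta-1,3-dien-1-yl]-2,6,6-trimethyl-7-oxabicyclo[2.2.1]heptan-2-ol | OC/C=C(C)/C=C/[C@]12O[C@H](CC1(C)C)C[C@@]2(C)O | intermediate (not isolated)
25 | [(2E,4E)-5-[(1S,2R,4R)-2-hydroxy-2,6,6-trimethyl-7-oxabicyclo[2.2.1]heptan-1-yl]-3-methylpenta-2,4-dien-1-yl]triphenylphosphonium bromide | [Br-].c1ccccc1[P+](c1ccccc1)(c1ccccc1)C/C=C(C)/C=C/[C@]12O[C@H](CC1(C)C)C[C@@]2(C)O | intermediate
26 | (2E,4E,6E)-2,7-dimethylocta-2,4,6-trienedial | O=C/C(C)=C/C=C/C=C(C)/C=O | starting material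
27 | phosphorus ylide of 25 | c1ccccc1[P+](c1ccccc1)(c1ccccc1)[CH-]/C=C(C)/C=C/[C@]12O[C@H](CC1(C)C)C[C@@]2(C)O | intermediate (not isolated)
28 | (2E,4E,6E,8E,10E,12E)-13-[(1S,2R,4R)-2-hydroxy-2,6,6-trimethyl-7-oxabicyclo[2.2.1]heptan-1-yl]-2,7,11-trimethyltrideca-2,4,6,8,10,12-hexaenal | CC(/C=C/C=C(C)/C=C/[C@]12O[C@H](CC1(C)C)C[C@@]2(C)O)=C\C=C\C=C(C)\C=O | intermediate
29 | phosphorus ylide of 13 | c1ccccc1[P+](c1ccccc1)(c1ccccc1)[CH-]/C=C(C)/C=C/[C@]1(O)C(C)(C)C[C@@H](O)C[C@]1(C)O | intermediate (not isolated)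
30 | (all-E)-(3R,5R,6S,3'R,5'S,6'S)-3,6-epoxy-5,6,5',6'-tetrahydro-β,β-carotene-5,3',5',6'-tetrol | CC(/C=C/C=C(C)/C=C/[C@]12O[C@H](CC1(C)C)C[C@@]2(C)O)=C\C=C\C=C(C)\C=C\C=C(C)\C=C\[C@]1(O)C(C)(C)C[C@@H](O)C[C@]1(C)O | target

**Step count and risks**

Total step count: 19. Longest linear sequence: 10 steps (steps 1–9 and 19, from 1 through 13 to 30).

Steps most likely to fail:

1. Step 16 (key step). The activated C3 oxygen may be lost by elimination to a cyclohexene, or be intercepted by the hydrazide, if closure through the boat conformer is too slow. The fallback closes the bridge from the other end, by cation capture at C6, and sets out from 2. H2O2 and NaOH (cat.) in MeOH at −10 °C would epoxidise the free γ-hydroxy enone cis to its hydroxyl (hydroxyl-guided nucleophilic epoxidation) to give (1R,5R,6R)-5-hydroxy-1,3,3-trimethyl-7-oxabicyclo[4.1.0]heptan-2-one F1. Addition of 19 (2.2 equiv) as in step 14 would give the propargylic diol (1R,5R,6R)-2-[(3E)-5-[(tert-butyldimethylsilyl)oxy]-3-methylpent-3-en-1-yn-1-yl]-1,3,3-trimethyl-7-oxabicyclo[4.1.0]heptane-2,5-diol F2, of which either epimer at the new carbinol is useful. LiAlH4 as in step 15 would give the all-cis triol (2R,4R)-1-[(1E,3E)-5-[(tert-butyldimethylsilyl)oxy]-3-methylpenta-1,3-dien-1-yl]-2,6,6-trimethylcyclohexane-1,2,4-triol F3. Pyridinium p-toluenesulfonate (cat.) in CH2Cl2 at 0 °C would ionise the tertiary, dienyl-stabilised C6–OH, and the cis C3–OH would capture the cation on its own face. The fallback comes back to the route at 23.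

2. Step 7. Water may attack C6 instead of C5, or a C5 cation may form and contract the ring or eliminate. The fallback moves the hydrolysis to a glycidic ester, where acid opening at the β-carbon is unambiguous, and sets out from 5. Pd(OAc)2, PPh3, CO, MeOH and Et3N would give methyl (4S)-4-[(tert-butyldimethylsilyl)oxy]-2,6,6-trimethylcyclohex-1-ene-1-carboxylate F4, and Bu4NF would give methyl (4S)-4-hydroxy-2,6,6-trimethylcyclohex-1-ene-1-carboxylate F5. CF3CO3H with Na2HPO4 would epoxidise the twisted tetrasubstituted double bond on the hydroxyl face to give methyl (1S,4R,6R)-4-hydroxy-2,2,6-trimethyl-7-oxabicyclo[4.1.0]heptane-1-carboxylate F6, any trans epoxide being separated. Dilute HClO4 in THF/H2O would open F6 at C5 with inversion to give methyl (1S,2S,4R)-1,2,4-trihydroxy-2,6,6-trimethylcyclohexane-1-carboxylate F7. i-Bu2AlH at −78 °C would give (1S,2S,4R)-1,2,4-trihydroxy-2,6,6-trimethylcyclohexane-1-carbaldehyde F8, and Wittig olefination with Ph3P=CHC(O)CH3 in toluene would come back to the route at 10.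

3. Step 9. The tertiary allylic C6 carbinol may ionise in competition with the C9 carbinol, leading to pinacol-type shift or allylic scrambling, so that no clean phosphonium salt forms. The fallback reverses the polarity of the last coupling and sets out from 10 and 28. Horner–Wadsworth–Emmons reaction of 10 with (EtO)2P(O)CH2CN and NaH would give (2E,4E)-3-methyl-5-[(1S,2S,4R)-1,2,4-trihydroxy-2,6,6-trimethylcyclohexyl]penta-2,4-dienenitrile F9, and i-Bu2AlH followed by mild hydrolysis would give (2E,4E)-3-methyl-5-[(1S,2S,4R)-1,2,4-trihydroxy-2,6,6-trimethylcyclohexyl]penta-2,4-dienal F10. NaBH4 would reduce 28 to (2E,4E,6E,8E,10E,12E)-13-[(1S,2R,4R)-2-hydroxy-2,6,6-trimethyl-7-oxabicyclo[2.2.1]heptan-1-yl]-2,7,11-trimethyltrideca-2,4,6,8,10,12-hexaen-1-ol F11, and PPh3·HBr would convert it into the corresponding C25 triphenylphosphonium bromide F12. Wittig reaction of F12 with F10 (NaOMe, then I2) would come back to the route at 30.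

Further compounds
F1 | step 16 | (1R,5R,6R)-5-hydroxy-1,3,3-trimethyl-7-oxabicyclo[4.1.0]heptan-2-one | O=C1C(C)(C)C[C@@H](O)[C@H]2O[C@@]12C
F2 | step 16 | (1R,5R,6R)-2-[(3E)-5-[(tert-butyldimethylsilyl)oxy]-3-methylpent-3-en-1-yn-1-yl]-1,3,3-trimethyl-7-oxabicyclo[4.1.0]heptane-2,5-diol (C2 epimers) | CC(C)(C)[Si](C)(C)OC/C=C(C)/C#CC1(O)C(C)(C)C[C@@H](O)[C@H]2O[C@@]12C
F3 | step 16 | (2R,4R)-1-[(1E,3E)-5-[(tert-butyldimethylsilyl)oxy]-3-methylpenta-1,3-dien-1-yl]-2,6,6-trimethylcyclohexane-1,2,4-triol (C1 epimers) | CC(C)(C)[Si](C)(C)OC/C=C(C)/C=C/C1(O)C(C)(C)C[C@@H](O)C[C@@]1(C)O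
F4 | step 7 | methyl (4S)-4-[(tert-butyldimethylsilyl)oxy]-2,6,6-trimethylcyclohex-1-ene-1-carboxylate | COC(=O)C1=C(C)C[C@H](O[Si](C)(C)C(C)(C)C)CC1(C)C
F5 | step 7 | methyl (4S)-4-hydroxy-2,6,6-trimethylcyclohex-1-ene-1-carboxylate | COC(=O)C1=C(C)C[C@H](O)CC1(C)C
F6 | step 7 | methyl (1S,4R,6R)-4-hydroxy-2,2,6-trimethyl-7-oxabicyclo[4.1.0]heptane-1-carboxylate | COC(=O)[C@@]12O[C@]1(C)C[C@H](O)CC2(C)C
F7 | step 7 | methyl (1S,2S,4R)-1,2,4-trihydroxy-2,6,6-trimethylcyclohexane-1-carboxylate | COC(=O)[C@]1(O)C(C)(C)C[C@@H](O)C[C@]1(C)O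
F8 | step 7 | (1S,2S,4R)-1,2,4-trihydroxy-2,6,6-trimethylcyclohexane-1-carbaldehyde | O=C[C@]1(O)C(C)(C)C[C@@H](O)C[C@]1(C)O
F9 | step 9 | (2E,4E)-3-methyl-5-[(1S,2S,4R)-1,2,4-trihydroxy-2,6,6-trimethylcyclohexyl]penta-2,4-dienenitrile | N#C/C=C(C)/C=C/[C@]1(O)C(C)(C)C[C@@H](O)C[C@]1(C)O
F10 | step 9 | (2E,4E)-3-methyl-5-[(1S,2S,4R)-1,2,4-trihydroxy-2,6,6-trimethylcyclohexyl]penta-2,4-dienal | O=C/C=C(C)/C=C/[C@]1(O)C(C)(C)C[C@@H](O)C[C@]1(C)O
F11 | step 9 | (2E,4E,6E,8E,10E,12E)-13-[(1S,2R,4R)-2-hydroxy-2,6,6-trimethyl-7-oxabicyclo[2.2.1]heptan-1-yl]-2,7,11-trimethyltrideca-2,4,6,8,10,12-hexaen-1-ol | CC(/C=C/C=C(C)/C=C/[C@]12O[C@H](CC1(C)C)C[C@@]2(C)O)=C\C=C\C=C(C)\CO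
F12 | step 9 | [(2E,4E,6E,8E,10E,12E)-13-[(1S,2R,4R)-2-hydroxy-2,6,6-trimethyl-7-oxabicyclo[2.2.1]heptan-1-yl]-2,7,11-trimethyltrideca-2,4,6,8,10,12-hexaen-1-yl]triphenylphosphonium bromide | [Br-].CC(/C=C/C=C(C)/C=C/[C@]12O[C@H](CC1(C)C)C[C@@]2(C)O)=C\C=C\C=C(C)\C[P+](c1ccccc1)(c1ccccc1)c1ccccc1
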